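**Plan**

1. Locants: resveratrol units a–d; in unit x, C7x/C8x are the two bridging carbons, C1x–C6x form the 4-oxyphenyl ring and C9x–C14x the resorcinol ring. The retrosynthesis cuts (i) the aryl–vinyl bond C1c–C7c, giving bromophenol 21 (units a and b plus the 4-oxyphenyl ring of unit c; 7 rings, 4 stereocentres) and styrene 13 (the resorcinol ring of unit c plus unit d; 4 rings, 2 stereocentres); (ii) C7b–C10a of the cycloheptane, leading back to a temporary dihydrobenzofuran O4c–C7b–C8b–C3c–C4c (20); (iii) C7b–C8b of that ring and C7–C8 of the two permanent dihydrobenzofurans (carbene C–H insertion); (iv) the aryl–C(=N) bonds (nitrile additions).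
2. Forward: nitrile 6 (the resorcinol ring of unit b or of unit c) → hydrazone → dihydrobenzofuran bromide 12, the one building block for units a/b and c/d. 12 → styrene 13. 12 → aryllithium + nitrile 15 → second C–H insertion (temporary furan on the 4-oxyphenyl ring of unit c) → acid ring expansion to the dibenzocycloheptane 21 → Heck union with 13 → debenzylation.
3. Stereochemistry: C8a, C8d and C8b come from the same catalyst, Rh2(S-PTAD)4, in the two C–H insertions. C7a and C7d come from acid equilibration to the 2,3-trans ring. C7b comes from the face-selective Friedel–Crafts closure of the seven-membered ring. The E alkene comes from syn β-hydride elimination in the Heck step.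
4. Feature used by the key step: C1c of the phenol ring of unit c is para to the phenolic oxygen O4c and carries only the C7c=C8c bridge to C9c of the benzofuran benzo ring of unit c. A para-bromophenol and an unactivated vinyl group are therefore enough. The bromine arrives with commercial 5-bromo-2-hydroxybenzonitrile, whose nitrile carbon becomes C8b and whose oxygen becomes O4c.

Key step: step 13

Remarks: Bn = benzyl; PTAD = (1-adamantyl)(phthalimido)acetate. Compounds 1, 4 and 14 are taken as commercially available.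
Assumption: Rh2(S-PTAD)4 is taken to give the (2R,3S)-cis-dihydrobenzofuran series in both insertions; if the sense of induction is the opposite, Rh2(R-PTAD)4 is used in steps 6 and 11.
Assumption on stereochemical precedent: the C7b outcome of step 12 is argued by analogy with the acid-induced rearrangement of the natural dihydrobenzofuran isomer, recalled rather than verified.

**Route**

Step 1
Reactants: 1 1,3-bis(benzyloxy)-5-bromobenzene
Product: 2 2,4-bis(benzyloxy)-6-bromobenzaldehyde
Conditions: POCl3, DMF, 0 → 70 °C; then H2O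
Reagents that add atoms: N,N-dimethylformamide, CN(C)C=O; water, O
Why: Vilsmeier–Haack formylation should take place at the ring carbon that is para to one benzyloxy group and ortho to the other (next to bromine), the position between the two ethers being more hindered.

Step 2
Reactants: 2 2,4-bis(benzyloxy)-6-bromobenzaldehyde
Product: 3 4-(benzyloxy)-2-bromo-6-hydroxybenzaldehyde
Conditions: MgBr2, Et2O/toluene, reflux; 1 M HCl
Reagents that add atoms: none
Why: Chelation-controlled ether cleavage: MgBr2 held between the aldehyde oxygen and the ortho ether oxygen should deliver bromide to that benzyl group only, leaving the para benzyl ether.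

Step 3
Reactants: 3 4-(benzyloxy)-2-bromo-6-hydroxybenzaldehyde; 4 1-(benzyloxy)-4-(chloromethyl)benzene
Product: 5 4-(benzyloxy)-2-{[4-(benzyloxy)benzyl]oxy}-6-bromobenzaldehyde
Conditions: K2CO3, DMF, 60 °C
Reagents that add atoms: none
Why: Williamson etherification of the phenoxide with a benzylic chloride; the new O–CH2 group is the later C–H insertion site and its aryl group becomes the 4-oxyphenyl ring of unit a (or of unit d).

Step 4
Reactants: 5 4-(benzyloxy)-2-{[4-(benzyloxy)benzyl]oxy}-6-bromobenzaldehyde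
Product: 6 4-(benzyloxy)-2-{[4-(benzyloxy)benzyl]oxy}-6-bromobenzonitrile
Conditions: I2, aq NH3, THF, rt
Reagents that add atoms: ammonia, N
Why: Oxidative conversion of an aldehyde into a nitrile through the N-iodo aldimine, a mild method that should tolerate benzyl ethers and the aryl bromide.

Step 5
Reactants: 6 4-(benzyloxy)-2-{[4-(benzyloxy)benzyl]oxy}-6-bromobenzonitrile; 1 1,3-bis(benzyloxy)-5-bromobenzene
Product: 9 hydrazone of [4-(benzyloxy)-2-{[4-(benzyloxy)benzyl]oxy}-6-bromophenyl][3,5-bis(benzyloxy)phenyl]methanone, via arylmagnesium bromide 7 (not isolated), via N–H ketimine 8 (not isolated)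
Conditions: 1, Mg, THF, 50 °C; then 6, THF/toluene, 70 °C (no copper); AcOH; N2H4·H2O, EtOH, 75 °C
Reagents that add atoms: hydrazine (as hydrate), NN
Why: Grignard addition to the nitrile should stop at the hindered metalated ketimine, and transimination of the N–H ketimine with hydrazine gives the hydrazone without passing through the doubly ortho-substituted ketone; copper is left out so that the ortho C–Br bond is not closed to an indazole.

Step 6
Reactants: 9 hydrazone of [4-(benzyloxy)-2-{[4-(benzyloxy)benzyl]oxy}-6-bromophenyl][3,5-bis(benzyloxy)phenyl]methanone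
Product: 11 (2R,3S)-6-(benzyloxy)-2-[4-(benzyloxy)phenyl]-3-[3,5-bis(benzyloxy)phenyl]-4-bromo-2,3-dihydro-1-benzofuran (2,3-cis), via diaryldiazomethane 10 (not isolated)
Conditions: MnO2, CH2Cl2, rt, filtration; Rh2(S-PTAD)4 (1 mol %), CH2Cl2, 0 °C
Reagents that add atoms: none
Why: Hydrazone oxidation followed by enantioselective intramolecular 1,5 C–H insertion of the donor/donor rhodium carbene into the benzylic ether C–H bond, a reaction type established for 2,3-diaryl-2,3-dihydrobenzofurans; the chiral carboxylate ligands set C3 (S) and the concerted insertion gives the 2,3-cis ring (C2 R).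

Step 7
Reactants: 11 (2R,3S)-cis-dihydrobenzofuran bromide
Product: 12 (2S,3S)-6-(benzyloxy)-2-[4-(benzyloxy)phenyl]-3-[3,5-bis(benzyloxy)phenyl]-4-bromo-2,3-dihydro-1-benzofuran (2,3-trans)
Conditions: TFA, CH2Cl2, 0 °C → rt
Reagents that add atoms: none
Why: Acid-mediated epimerisation: reversible ionisation of the C2–O bond to the 4-benzyloxybenzyl cation and reclosure should give the thermodynamically favoured trans ring (C2 becomes S) while C3 is untouched.

Step 8
Reactants: 12 (2S,3S)-trans-dihydrobenzofuran bromide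
Product: 13 (2S,3S)-6-(benzyloxy)-2-[4-(benzyloxy)phenyl]-3-[3,5-bis(benzyloxy)phenyl]-4-ethenyl-2,3-dihydro-1-benzofuran
Conditions: 4,4,5,5-tetramethyl-2-vinyl-1,3,2-dioxaborolane, PdCl2(dppf) (5 mol %), K2CO3, dioxane/H2O, 80 °C
Reagents that add atoms: 4,4,5,5-tetramethyl-2-vinyl-1,3,2-dioxaborolane, C=CB1OC(C)(C)C(C)(C)O1
Why: Suzuki–Miyaura vinylation of an aryl bromide; the mildly basic conditions should not touch the two stereocentres.

Step 9
Reactants: 14 5-bromo-2-hydroxybenzonitrile; 4 1-(benzyloxy)-4-(chloromethyl)benzene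
Product: 15 2-{[4-(benzyloxy)benzyl]oxy}-5-bromobenzonitrile
Conditions: K2CO3, DMF, 60 °C
Reagents that add atoms: none
Why: Williamson etherification; this one compound supplies the 4-oxyphenyl ring of unit c with its para bromine, the future C8b (nitrile carbon), O4c and, in the benzyl group, C7b with the 4-oxyphenyl ring of unit b.

Step 10
Reactants: 12 (2S,3S)-trans-dihydrobenzofuran bromide; 15 2-{[4-(benzyloxy)benzyl]oxy}-5-bromobenzonitrile
Product: 18 hydrazone of (2-{[4-(benzyloxy)benzyl]oxy}-5-bromophenyl){(2S,3S)-6-(benzyloxy)-2-[4-(benzyloxy)phenyl]-3-[3,5-bis(benzyloxy)phenyl]-2,3-dihydro-1-benzofuran-4-yl}methanone, via aryllithium 16 (not isolated), via N–H ketimine 17 (not isolated)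
Conditions: n-BuLi, THF, −78 °C; then 15, −78 → −30 °C; AcOH; N2H4·H2O, EtOH, 60 °C
Reagents that add atoms: hydrazine (as hydrate), NN
Why: Bromine–lithium exchange, addition of the aryllithium to the nitrile (much faster at low temperature than exchange with the second aryl bromide) and transimination with hydrazine should give the hindered hydrazone directly; the stereocentres are not involved.

Step 11
Reactants: 18 hydrazone from step 10
Product: 20 (2R,3S)-2-[4-(benzyloxy)phenyl]-5-bromo-3-{(2S,3S)-6-(benzyloxy)-2-[4-(benzyloxy)phenyl]-3-[3,5-bis(benzyloxy)phenyl]-2,3-dihydro-1-benzofuran-4-yl}-2,3-dihydro-1-benzofuran (temporary cis-dihydrobenzofuran on the 4-oxyphenyl ring of unit c), via diaryldiazomethane 19 (not isolated)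
Conditions: MnO2, CH2Cl2, rt, filtration; Rh2(S-PTAD)4 (1 mol %), CH2Cl2, 0 °C
Reagents that add atoms: none
Why: Second rhodium-carbene 1,5 C–H insertion, now into the O4c–CH2 group on the 4-oxyphenyl ring of unit c; the same catalyst should set C8b (S) under catalyst control, and C7b (R, cis) is only provisional because step 12 ionises it.

Step 12
Reactants: 20 bis(dihydrobenzofuran) from step 11
Product: 21 bromophenol: (7aS,8aS,7bS,8bS)-dibenzocycloheptane fused to the unit-a dihydrobenzofuran, with 4-(benzyloxy)phenyl on C7a and C7b, benzyloxy on C11a, C13a and C13b, and the 5-bromo-2-hydroxyphenyl ring of unit c on C8b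
Conditions: TFA, CH2Cl2, −20 → 0 °C
Reagents that add atoms: none
Why: Acid should ionise the C7b–O4c bond of the temporary dihydrobenzofuran to the 4-benzyloxybenzyl cation, which C10a of the resorcinol ring of unit a captures in a seven-membered Friedel–Crafts closure (the ring expansion by which this ring system is understood to arise from its dihydrobenzofuran isomer); C8b is untouched, C7b is expected to be set by attack on the cation face that leaves the 4-oxyphenyl rings of units b and c cis to each other and on the side of H8a, and the permanent dihydrobenzofuran can only reclose to its trans form.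

Step 13
Reactants: 21 bromophenol (units a and b plus the 4-oxyphenyl ring of unit c); 13 (2S,3S)-4-ethenyl-dihydrobenzofuran (the resorcinol ring of unit c plus unit d)
Product: 22 nona-O-benzyl ether of the target (all phenols benzylated except O4c), (7aS,8aS,7bS,8bS,7dS,8dS), E alkene
Conditions: Pd2(dba)3 (2.5 mol %), P(t-Bu)3·HBF4 (10 mol %), Cy2NMe, 1,4-dioxane, 80 °C
Reagents that add atoms: none
Why: Mizoroki–Heck arylation: zerovalent palladium inserts into the C1c–Br bond of 21, the aryl–palladium species adds syn across the vinyl group of 13 with the aryl group going to the unsubstituted terminus C7c and palladium to the benzylic carbon C8c, and syn β-hydride elimination from the rotamer with the two aryl groups anti releases the E stilbene while the amine regenerates the catalyst. The closest known reaction type is the Heck synthesis of stilbenes from electron-rich aryl bromides and styrenes with bulky trialkylphosphine–palladium catalysts, which tolerates free phenols. No ring is closed and no stereocentre is created; the only new stereo element, the C7c=C8c geometry, is controlled by the syn elimination, which strongly favours E. The step needs regioselectivity for the terminal carbon, secured by the steric bias of a monosubstituted styrene and the neutral bromide-bound palladium pathway, and chemoselectivity, secured because 21 holds one C–Br bond and 13 one alkene. The six stereocentres should survive because the medium is neither acidic nor strongly basic, the phenol of 21 stays un-ionised with an amine base in dioxane, and no dihydrobenzofuran carries a free para-hydroxyphenyl group that could open it.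

Step 14
Reactants: 22 nona-O-benzyl ether of the target
Product: 23 target CNP0266373.2, (7aS,8aS,7bS,8bS,7dS,8dS), E alkene
Conditions: BCl3, pentamethylbenzene, CH2Cl2, −78 °C; MeOH quench, aqueous work-up
Reagents that add atoms: none
Why: Lewis-acid cleavage of aryl benzyl ethers with pentamethylbenzene as non-basic benzyl-cation scavenger at low temperature, chosen because it should leave the stilbene, the two dihydrobenzofurans and the cis-diaryl cycloheptane intact.

**Compound list**

1 | 1,3-bis(benzyloxy)-5-bromobenzene | Brc1cc(OCc2ccccc2)cc(OCc2ccccc2)c1 | starting material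
2 | 2,4-bis(benzyloxy)-6-bromobenzaldehyde | O=Cc1c(Br)cc(OCc2ccccc2)cc1OCc1ccccc1 | intermediate
3 | 4-(benzyloxy)-2-bromo-6-hydroxybenzaldehyde | O=Cc1c(O)cc(OCc2ccccc2)cc1Br | intermediate
4 | 1-(benzyloxy)-4-(chloromethyl)benzene | ClCc1ccc(OCc2ccccc2)cc1 | starting material
5 | 4-(benzyloxy)-2-{[4-(benzyloxy)benzyl]oxy}-6-bromobenzaldehyde | O=Cc1c(Br)cc(OCc2ccccc2)cc1OCc1ccc(OCc2ccccc2)cc1 | intermediate
6 | 4-(benzyloxy)-2-{[4-(benzyloxy)benzyl]oxy}-6-bromobenzonitrile | N#Cc1c(Br)cc(OCc2ccccc2)cc1OCc1ccc(OCc2ccccc2)cc1 | intermediate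
7 | [3,5-bis(benzyloxy)phenyl]magnesium bromide (formed in the flask) | Br[Mg]c1cc(OCc2ccccc2)cc(OCc2ccccc2)c1 | intermediate
8 | [4-(benzyloxy)-2-{[4-(benzyloxy)benzyl]oxy}-6-bromophenyl][3,5-bis(benzyloxy)phenyl]methanimine (formed in the flask) | N=C(c1cc(OCc2ccccc2)cc(OCc2ccccc2)c1)c1c(Br)cc(OCc2ccccc2)cc1OCc1ccc(OCc2ccccc2)cc1 | intermediate
9 | hydrazone of [4-(benzyloxy)-2-{[4-(benzyloxy)benzyl]oxy}-6-bromophenyl][3,5-bis(benzyloxy)phenyl]methanone | NN=C(c1cc(OCc2ccccc2)cc(OCc2ccccc2)c1)c1c(Br)cc(OCc2ccccc2)cc1OCc1ccc(OCc2ccccc2)cc1 | intermediate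
10 | [4-(benzyloxy)-2-{[4-(benzyloxy)benzyl]oxy}-6-bromophenyl][3,5-bis(benzyloxy)phenyl]diazomethane (formed in the flask) | [N-]=[N+]=C(c1cc(OCc2ccccc2)cc(OCc2ccccc2)c1)c1c(Br)cc(OCc2ccccc2)cc1OCc1ccc(OCc2ccccc2)cc1 | intermediate
11 | (2R,3S)-6-(benzyloxy)-2-[4-(benzyloxy)phenyl]-3-[3,5-bis(benzyloxy)phenyl]-4-bromo-2,3-dihydro-1-benzofuran (cis) | Brc1cc(OCc2ccccc2)cc2c1[C@H](c1cc(OCc3ccccc3)cc(OCc3ccccc3)c1)[C@H](c1ccc(OCc3ccccc3)cc1)O2 | intermediate
12 | (2S,3S)-6-(benzyloxy)-2-[4-(benzyloxy)phenyl]-3-[3,5-bis(benzyloxy)phenyl]-4-bromo-2,3-dihydro-1-benzofuran (trans) | Brc1cc(OCc2ccccc2)cc2c1[C@H](c1cc(OCc3ccccc3)cc(OCc3ccccc3)c1)[C@@H](c1ccc(OCc3ccccc3)cc1)O2 | intermediate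
13 | (2S,3S)-6-(benzyloxy)-2-[4-(benzyloxy)phenyl]-3-[3,5-bis(benzyloxy)phenyl]-4-ethenyl-2,3-dihydro-1-benzofuran | C=Cc1cc(OCc2ccccc2)cc2c1[C@H](c1cc(OCc3ccccc3)cc(OCc3ccccc3)c1)[C@@H](c1ccc(OCc3ccccc3)cc1)O2 | intermediate
14 | 5-bromo-2-hydroxybenzonitrile | N#Cc1cc(Br)ccc1O | starting material
15 | 2-{[4-(benzyloxy)benzyl]oxy}-5-bromobenzonitrile | N#Cc1cc(Br)ccc1OCc1ccc(OCc2ccccc2)cc1 | intermediate
16 | {(2S,3S)-6-(benzyloxy)-2-[4-(benzyloxy)phenyl]-3-[3,5-bis(benzyloxy)phenyl]-2,3-dihydro-1-benzofuran-4-yl}lithium (formed in the flask) | [Li]c1cc(OCc2ccccc2)cc2c1[C@H](c1cc(OCc3ccccc3)cc(OCc3ccccc3)c1)[C@@H](c1ccc(OCc3ccccc3)cc1)O2 | intermediate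
17 | (2-{[4-(benzyloxy)benzyl]oxy}-5-bromophenyl){(2S,3S)-6-(benzyloxy)-2-[4-(benzyloxy)phenyl]-3-[3,5-bis(benzyloxy)phenyl]-2,3-dihydro-1-benzofuran-4-yl}methanimine (formed in the flask) | N=C(c1cc(Br)ccc1OCc1ccc(OCc2ccccc2)cc1)c1cc(OCc2ccccc2)cc2c1[C@H](c1cc(OCc3ccccc3)cc(OCc3ccccc3)c1)[C@@H](c1ccc(OCc3ccccc3)cc1)O2 | intermediate
18 | hydrazone of (2-{[4-(benzyloxy)benzyl]oxy}-5-bromophenyl){(2S,3S)-6-(benzyloxy)-2-[4-(benzyloxy)phenyl]-3-[3,5-bis(benzyloxy)phenyl]-2,3-dihydro-1-benzofuran-4-yl}methanone | NN=C(c1cc(Br)ccc1OCc1ccc(OCc2ccccc2)cc1)c1cc(OCc2ccccc2)cc2c1[C@H](c1cc(OCc3ccccc3)cc(OCc3ccccc3)c1)[C@@H](c1ccc(OCc3ccccc3)cc1)O2 | intermediate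
19 | diazo compound from 18 (formed in the flask) | [N-]=[N+]=C(c1cc(Br)ccc1OCc1ccc(OCc2ccccc2)cc1)c1cc(OCc2ccccc2)cc2c1[C@H](c1cc(OCc3ccccc3)cc(OCc3ccccc3)c1)[C@@H](c1ccc(OCc3ccccc3)cc1)O2 | intermediate
20 | (2R,3S)-2-[4-(benzyloxy)phenyl]-5-bromo-3-{(2S,3S)-6-(benzyloxy)-2-[4-(benzyloxy)phenyl]-3-[3,5-bis(benzyloxy)phenyl]-2,3-dihydro-1-benzofuran-4-yl}-2,3-dihydro-1-benzofuran | Brc1ccc2c(c1)[C@H](c1cc(OCc3ccccc3)cc3c1[C@H](c1cc(OCc4ccccc4)cc(OCc4ccccc4)c1)[C@@H](c1ccc(OCc4ccccc4)cc1)O3)[C@H](c1ccc(OCc3ccccc3)cc1)O2 | intermediate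
21 | bromophenol, (7aS,8aS,7bS,8bS): dibenzocycloheptane fused to the unit-a dihydrobenzofuran, five benzyl ethers, 5-bromo-2-hydroxyphenyl on C8b | c1ccccc1COc1ccc([C@H]2c3c(OCc5ccccc5)cc(OCc5ccccc5)cc3[C@H]3c4c(cc(OCc5ccccc5)cc4[C@H]2c2cc(Br)ccc2O)O[C@@H]3c2ccc(OCc5ccccc5)cc2)cc1 | intermediate
22 | nona-O-benzyl ether of the target (O4c free), E alkene | c1ccccc1COc1ccc([C@H]2c3c(OCc6ccccc6)cc(OCc6ccccc6)cc3[C@H]3c4c(cc(OCc6ccccc6)cc4[C@H]2c2cc(/C=C/c4cc(OCc6ccccc6)cc5c4[C@H](c4cc(OCc6ccccc6)cc(OCc6ccccc6)c4)[C@@H](c4ccc(OCc6ccccc6)cc4)O5)ccc2O)O[C@@H]3c2ccc(OCc6ccccc6)cc2)cc1 | intermediate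
23 | CNP0266373.2, (7aS,8aS,7bS,8bS,7dS,8dS), E alkene | Oc1ccc([C@H]2c3c(O)cc(O)cc3[C@H]3c4c(cc(O)cc4[C@H]2c2cc(/C=C/c4cc(O)cc5c4[C@H](c4cc(O)cc(O)c4)[C@@H](c4ccc(O)cc4)O5)ccc2O)O[C@@H]3c2ccc(O)cc2)cc1 | target

**Step count**

Total: 14 steps. Longest linear sequence: 12 steps (1 → 2 → 3 → 5 → 6 → 9 → 11 → 12 → 18 → 20 → 21 → 22 → 23).

**Steps most likely to fail**

Step 11. The rhodium carbene may be intercepted by the electron-rich resorcinol ring of unit a (aromatic substitution instead of C–H insertion), or the resident stereocentres may oppose the catalyst so that facial selectivity at C8b is poor. The fallback avoids a carbene and sets out from 12. Lithiation as in step 10 and addition to the sodium salt of 5-bromo-2-hydroxybenzaldehyde should give the diaryl carbinol (5-bromo-2-hydroxyphenyl){(2S,3S)-6-(benzyloxy)-2-[4-(benzyloxy)phenyl]-3-[3,5-bis(benzyloxy)phenyl]-2,3-dihydro-1-benzofuran-4-yl}methanol F1. Exchange of its hydroxyl group with p-TolSO2Na and formic acid should give the p-tolyl sulfone F2, a standard precursor of an ortho-quinone methide. Treatment of F2 with [4-(benzyloxy)benzyl]dimethylsulfonium chloride F3 (from 4 and dimethyl sulfide) and Cs2CO3 in CH2Cl2 should release the ortho-quinone methide and the sulfonium ylide, whose formal (4+1) annulation closes the trans-dihydrobenzofuran F4, the C7b epimer of 20. The C8b epimers would be separated at this stage. Because step 12 ionises C7b, F4 comes back to the route at 21 under the conditions of step 12.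

Step 12. Acid strong enough to ionise the benzyl-protected C7b–O bond may also start benzyl transfer from the resorcinol ethers, allow a 1,2-hydride shift from C8b before ring closure, or equilibrate the cis-7b,8b product to its trans isomer. The fallback moves the ring expansion to the free-phenol stage and sets out from 20. Heck coupling of 20 with 13 under the conditions of step 13 should give the nona-O-benzyl ether of the dihydrobenzofuran isomer of the target F5. BCl3 and pentamethylbenzene at −78 °C should then give the free polyphenol F6. In F6 the 4-hydroxyphenyl ring of unit b carries a free para-hydroxyl group, so dilute formic acid in methanol should open the C7b–O bond through the para-quinone methide and close the cycloheptane, as in the natural series. This comes back to the route at 23.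

Step 14. During nine ether cleavages the Lewis acid may protonate the electron-rich stilbene, which then cyclises onto a neighbouring resorcinol ring, or may ionise benzylic C–O and C–C bonds of the product. The fallback removes the benzyl groups before the stilbene exists and sets out from 21 and 12. BCl3 and pentamethylbenzene should convert 21 into the hexaphenol bromide F7 and 12 into the tetraphenol bromide F8. Suzuki–Miyaura vinylation of F8 (vinylboronic ester, PdCl2(dppf), K2CO3) should give the tetraphenol styrene F9. A Heck coupling of the unprotected partners F7 and F9 (Pd(OAc)2, P(o-tol)3, Et3N, DMF, 90 °C, inert atmosphere) then forms the C1c–C7c bond as the last step and comes back to the route at 23.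

**Further compounds**

F1 | step 11 | (5-bromo-2-hydroxyphenyl){(2S,3S)-6-(benzyloxy)-2-[4-(benzyloxy)phenyl]-3-[3,5-bis(benzyloxy)phenyl]-2,3-dihydro-1-benzofuran-4-yl}methanol (both carbinol epimers) | OC(c1cc(Br)ccc1O)c1cc(OCc2ccccc2)cc2c1[C@H](c1cc(OCc3ccccc3)cc(OCc3ccccc3)c1)[C@@H](c1ccc(OCc3ccccc3)cc1)O2
F2 | step 11 | 4-bromo-2-[{(2S,3S)-6-(benzyloxy)-2-[4-(benzyloxy)phenyl]-3-[3,5-bis(benzyloxy)phenyl]-2,3-dihydro-1-benzofuran-4-yl}(4-methylbenzenesulfonyl)methyl]phenol | Cc1ccc(cc1)S(=O)(=O)C(c1cc(Br)ccc1O)c1cc(OCc2ccccc2)cc2c1[C@H](c1cc(OCc3ccccc3)cc(OCc3ccccc3)c1)[C@@H](c1ccc(OCc3ccccc3)cc1)O2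
F3 | step 11 | [4-(benzyloxy)benzyl]dimethylsulfonium chloride | C[S+](C)Cc1ccc(OCc2ccccc2)cc1.[Cl-]
F4 | step 11 | (2S,3S)-2-[4-(benzyloxy)phenyl]-5-bromo-3-{(2S,3S)-6-(benzyloxy)-2-[4-(benzyloxy)phenyl]-3-[3,5-bis(benzyloxy)phenyl]-2,3-dihydro-1-benzofuran-4-yl}-2,3-dihydro-1-benzofuran (trans, C7b epimer of 20) | Brc1ccc2c(c1)[C@H](c1cc(OCc3ccccc3)cc3c1[C@H](c1cc(OCc4ccccc4)cc(OCc4ccccc4)c1)[C@@H](c1ccc(OCc4ccccc4)cc1)O3)[C@@H](c1ccc(OCc3ccccc3)cc1)O2
F5 | step 12 | nona-O-benzyl ether of the dihydrobenzofuran isomer of the target (Heck product of 20 and 13), E alkene | c1(cc(OCc2ccccc2)cc2c1[C@H](c1cc(OCc3ccccc3)cc(OCc3ccccc3)c1)[C@@H](c1ccc(OCc3ccccc3)cc1)O2)/C=C/c1ccc2c(c1)[C@H](c1cc(OCc3ccccc3)cc3c1[C@H](c1cc(OCc4ccccc4)cc(OCc4ccccc4)c1)[C@@H](c1ccc(OCc4ccccc4)cc1)O3)[C@H](c1ccc(OCc3ccccc3)cc1)O2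
F6 | step 12 | dihydrobenzofuran isomer of the target with nine free phenols (O4c–C7b ring intact), E alkene | c1(cc(O)cc2c1[C@H](c1cc(O)cc(O)c1)[C@@H](c1ccc(O)cc1)O2)/C=C/c1ccc2c(c1)[C@H](c1cc(O)cc3c1[C@H](c1cc(O)cc(O)c1)[C@@H](c1ccc(O)cc1)O3)[C@H](c1ccc(O)cc1)O2
F7 | step 14 | hexaphenol bromide (21 without benzyl groups), (7aS,8aS,7bS,8bS) | Oc1ccc([C@H]2c3c(O)cc(O)cc3[C@H]3c4c(cc(O)cc4[C@H]2c2cc(Br)ccc2O)O[C@@H]3c2ccc(O)cc2)cc1
F8 | step 14 | (2S,3S)-4-bromo-3-(3,5-dihydroxyphenyl)-2-(4-hydroxyphenyl)-2,3-dihydro-1-benzofuran-6-ol | Brc1cc(O)cc2c1[C@H](c1cc(O)cc(O)c1)[C@@H](c1ccc(O)cc1)O2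
F9 | step 14 | (2S,3S)-3-(3,5-dihydroxyphenyl)-4-ethenyl-2-(4-hydroxyphenyl)-2,3-dihydro-1-benzofuran-6-ol | C=Cc1cc(O)cc2c1[C@H](c1cc(O)cc(O)c1)[C@@H](c1ccc(O)cc1)O2
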